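Read at 40 min in Thursday's flask and at 120 min in Monday's, the charge is shared among the columns, and the balance of the protic impurity, the limiting reagent of a one-for-one loss and a smaller charge than the starting material, shows how much there is to share.

| setting | midnight | autumn | Thursday's | Monday's |
|---|---|---|---|---|
| starting material | 0.10 M | 0.10 M | 0.10 M | 0.10 M |
| reagent in the second phase | 0.13 M | 0.13 M | 0.130 M | 0.130 M |
| protic impurity | 0.025 M | 0.038 M | 0.0500 M | 0.0500 M |
| remark | run made earlier | run made earlier |  |  |
| time |  |  | 40 min | 120 min |
| volume of the second phase over the first |  |  | 1.0 | 1.0 |

| run | time / min | over-reacted product / % | starting material / % | target / % | over-reaction product / % |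
|---|---|---|---|---|---|
| midnight | 6.00 | 0 | 74.8 | 3.6 | 0.4 |
| midnight | 12.0 | 0.1 | 66.0 | 8.7 | 1.5 |
| midnight | 20.0 | 0.7 | 58.8 | 11.2 | 4.1 |
| midnight | 25.0 | 1.3 | 55.7 | 12.1 | 6.1 |
| midnight | 30.0 | 2.0 | 53.1 | 11.5 | 8.6 |
| midnight | 40.0 | 2.8 | 48.0 | 11.4 | 12.2 |
| autumn | 6.00 | 0 | 65.0 | 3.8 | 0.9 |
| autumn | 12.0 | 0.3 | 55.2 | 7.8 | 1.5 |
| autumn | 20.0 | 0.4 | 48.3 | 9.5 | 4.3 |
| autumn | 25.0 | 1.3 | 45.0 | 9.5 | 5.5 |
| autumn | 30.0 | 1.6 | 42.8 | 10.1 | 7.1 |
| autumn | 40.0 | 2.8 | 38.6 | 9.4 | 10.7 |

(scatter of a reading: 0.3 percentage points)

- in the second phase: reagent in the second phase; everything else is in the first
- charges count per volume of the first phase; a concentration in a rate is the amount of a species over the volume of its own phase; every rate counts per litre of the first phase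
- the earlier runs hold the two phases in the same ratio of volumes as the flask asked about

* which of these there is most of at the end, counted by the starting material in it, Thursday's (target / over-reaction product / starting material / over-reacted product)
* which of these there is most of at the end, counted by the starting material in it, Monday's (target / over-reaction product / starting material / over-reacted product)
* the largest of these amounts at the end, in percent of the starting material charged, Thursday's
* the largest of these amounts at the end, in percent of the starting material charged, Monday's

At 40.0 min the midnight run is missing 25.6 % of its charge and the autumn run 38.5 %, against impurity charges of 25.0 % and 38.0 % of the starting material. Both new flasks are therefore reckoned to keep 50.0 %, the open share, which is the fraction of the charge left once the impurity has taken its equal amount.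

Autumn's starting material at 40.0 min is 62.3 % of its own open share and stands higher than any other column, which gives Thursday's 31.1 % of starting material, in the lead. The decline read between autumn's last two readings, 0.0103 min⁻¹, if it simply goes on, puts this at 13.6 % on Monday's, and the ratio of target to starting material in autumn's last readings, 0.244, adds an estimated 3.32 % of target. Inside the open share that leaves 33.1 % of the charge, and the split in autumn's last readings gives over-reaction product 0.793 of it, an estimated 26.2 %, more than the starting material reckoned for Monday's.

The forecast names starting material at 31 % for Thursday's and starting material at 17.5 % for Monday's, adding “This call is closer”, and so parts from this reckoning on Monday's.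

The flasks give starting material at 30.4 % on Thursday's and over-reaction product at 24.8 % on Monday's.

    reagent in the reaction phase ⇌ reagent in the second phase, rate k1*([reagent in the reaction phase] - [reagent in the second phase]/K1) per volume of the first phase (partition coefficient = 2.90, kL = 0.00130 s⁻¹)
    starting material + reagent in the reaction phase ⇌ target (K = 14.0 M⁻¹, k = 0.0300 M⁻¹ s⁻¹)
    reagent in the reaction phase + target → over-reacted product (k = 0.00670 M⁻¹ s⁻¹)
    starting material + protic impurity → quenched substrate (k = 0.0560 M⁻¹ s⁻¹)
    target → over-reaction product (k = 5.80 × 10⁻⁴ s⁻¹)

Monday's columns add up to 50.0 %, beside an open share of 50.0 %, while quenched substrate holds 50.0 %. A flask like Thursday's but with 0.013 M of protic impurity has an open share of 87.0 %, and autumn's fraction puts its starting material at 54.2 %. At 40.0 min that flask holds 57.6 % of starting material, its columns add up to 87.0 %, and its quenched substrate stands at 13.0 %.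

(The runs are calculated on assumed constants; noise was put on by code.)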